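The data are calculated for an exercise; noise was put on by code.

Product in the spring run has to come from a small charge of partner, and one partner goes into each product. The partner is therefore the limiting reagent, and product cannot pass 16.2% of the starting material charged. How near it comes turns on two times: the 9.0 min allowed, and the use-up time, meaning the partner charge divided by its rate early in the run.

| setting | dawn | winter | spring |
|---|---|---|---|
| starting material | 0.800 M | 0.800 M | 1.60 M |
| partner | 0.800 M | 2.40 M | 0.260 M |
| time |  |  | 9.0 min |

| run | time / min | [product] / M |
|---|---|---|
| dawn run | 0.36 | 0 |
| dawn run | 0.57 | 0.009 |
| dawn run | 0.90 | 0.020 |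
| dawn run | 1.4 | 0.047 |
| dawn run | 2.3 | 0.115 |
| dawn run | 3.6 | 0.182 |
| dawn run | 5.7 | 0.295 |
| dawn run | 9.0 | 0.410 |
| winter run | 0.36 | 0.007 |
| winter run | 0.57 | 0.025 |
| winter run | 0.90 | 0.067 |
| winter run | 1.4 | 0.111 |
| winter run | 2.3 | 0.220 |
| winter run | 3.6 | 0.359 |
| winter run | 5.7 | 0.531 |
| winter run | 9.0 | 0.662 |

(readings scatter by 0.008 M)

- the exponent of [partner] in the starting rate at the charge of the dawn run (at the point where two percent of the starting material have become product)
- product in the spring run at 9.0 min, as a share of the starting material charged

- Overall: starting material + partner -> product.
- Constant volume, constant temperature.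
- The analysis sees a species whether free or bound.
- An order is taken over about fifteen percent of the charge, up and down.

To reckon that rate, we compare the two earlier runs over the same stretch of time. Between 1.4 min and 3.6 min the readings of the dawn run give an average rate of 0.0614 M min⁻¹, and those of the winter run 0.113 M min⁻¹. Both runs were charged with the same starting material, with partner differing by a factor of 3.00, so our exponent of partner, read over this stretch, is 0.554. We also assume the rate is proportional to starting material, which these two runs cannot test. The spring rate is then 0.0659 M min⁻¹. The partner charge divided by that rate is 3.95 min, our use-up time. The time allowed is 2.28 use-up times. If partner falls exponentially, 89.8% of the ceiling is reached, which gives us 14.6%.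

The forecast gives 0.6 and 14.3%, in its words “That is saturation in partner”.

The flask gives an exponent of 0.43.

    starting material + partner → intermediate (0.4176 M⁻¹ min⁻¹)
    intermediate → product (1.218 min⁻¹)
    2 partner ⇌ idle reagent dimer, settled at all times (1.300 M⁻¹)
    2 starting material ⇌ idle substrate dimer, settled at all times (0.5030 M⁻¹)

The spring run gives 14.5%, which is 89.5% of the ceiling, against our 89.8% from a use-up time of 3.95 min. Fitted to the readings, the true steps leave a root mean square residual of 0.63 in units of the scatter, and a power law 3.0. In the dawn run the same reckoning gives a use-up time of 13.0 min, and so 50.0% of the partner charge at 9.0 min, where the reading is 51.2%.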